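**Retrosynthetic overview**
- The ten-membered ring is closed last by ring-closing metathesis at C4=C5 (Z); the C1 carbinol and the C3 acetate are set together by an Evans–Tishchenko reduction of a C3-hydroxy C1-enone.
- The C1–C10 bond comes from a Nozaki–Hiyama–Kishi union of an east (E)-alkenyl iodide carrying the α-methylene-γ-lactone with a west aldehyde made from (S)-α-hydroxy-γ-butyrolactone (supplies C3).
- East half: the C7–C8 bond and both its stereocentres come from a [2,3]-Wittig rearrangement of a (Z)-allyl but-2-ynyl ether, steered by the C6 centre of (R)-glyceraldehyde acetonide; the ether is assembled by a one-pot oxa-Michael/Horner–Wadsworth–Emmons reaction.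
- Ring order: γ-lactone first (step 8), ten-membered carbocycle last (step 20).

Assumption: atom labels C1–C15 in names and explanations follow the germacranolide skeleton of the target (C11–C13 = methylene-lactone carbons, C14 = methyl on C10, C15 = hydroxymethyl on C4); the target is (1S,3S,6R,7R,8R).

**Route**

Step 1
Reactants: 1 ethyl 2-(diethoxyphosphoryl)acrylate; 2 but-2-yn-1-ol; 3 (R)-2,2-dimethyl-1,3-dioxolane-4-carbaldehyde
Product: 5 ethyl (2E)-2-[(but-2-yn-1-yloxy)methyl]-3-[(4S)-2,2-dimethyl-1,3-dioxolan-4-yl]prop-2-enoate, via sodium phosphonate carbanion 4 (not isolated)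
Conditions: NaH, THF, 0 °C (2, then 1); then 3, −78 °C → rt
Reagents that add atoms: none
Why: Oxa-Michael addition of the sodium alkoxide of 2 to vinylphosphonate 1 gives the stabilised carbanion 4, whose Horner–Wadsworth–Emmons olefination of 3 gives mainly the (E)-enoate (ester trans to the dioxolane; minor Z isomer removed by chromatography) without touching the bought stereocentre.

Step 2
Reactants: 5
Product: 6 (2Z)-2-[(but-2-yn-1-yloxy)methyl]-3-[(4S)-2,2-dimethyl-1,3-dioxolan-4-yl]prop-2-en-1-ol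
Conditions: iBu2AlH (2.3 equiv), CH2Cl2, −78 °C
Reagents that add atoms: none
Why: 1,2-Reduction of the enoate ester by the aluminium hydride gives the allylic alcohol with the olefin geometry unchanged (only the descriptor changes because the priorities change).

Step 3
Reactants: 6
Product: 7 tert-butyl({(2E)-2-[(but-2-yn-1-yloxy)methyl]-3-[(4S)-2,2-dimethyl-1,3-dioxolan-4-yl]prop-2-en-1-yl}oxy)dimethylsilane
Conditions: TBSCl, imidazole, DMF, rt
Reagents that add atoms: tert-butyldimethylsilyl chloride, CC(C)(C)[Si](C)(C)Cl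
Why: Silylation of the primary alcohol masks it against the strong base of step 4.

Step 4
Reactants: 7
Product: 9 (3R,4S)-2-({[tert-butyl(dimethyl)silyl]oxy}methyl)-3-[(4S)-2,2-dimethyl-1,3-dioxolan-4-yl]hept-1-en-5-yn-4-ol, via lithiated propargylic ether 8 (not isolated)
Conditions: n-BuLi (1.3 equiv), THF, −78 °C; aq. NH4Cl
Reagents that add atoms: none
Why: [2,3]-Wittig rearrangement: carbanion 8 attacks C7 through a five-membered envelope transition state, the cis-placed migrating CH2–O terminus and an exo alkynyl group giving the syn C7/C8 relationship, while A(1,3) strain holds H6 in the olefin plane and the new bond forms anti to the C6–O bond, so the bought C6 centre sets both new stereocentres.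

Step 5
Reactants: 9
Product: 11 (2E,4S,5R)-6-({[tert-butyl(dimethyl)silyl]oxy}methyl)-5-[(4S)-2,2-dimethyl-1,3-dioxolan-4-yl]-2-iodohepta-2,6-dien-4-ol, via alkenylzirconocene 10 (not isolated)
Conditions: Cp2Zr(H)Cl (2.2 equiv), THF, rt; then I2, 0 °C
Reagents that add atoms: iodine, II
Why: Hydrozirconation–iodination: syn addition of Zr–H places zirconium on the less hindered methyl-bearing C10 (distal to the zirconium alkoxide at C8) and iodinolysis with retention gives the (E)-alkenyl iodide, the 1,1-disubstituted olefin reacting much more slowly.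

Step 6
Reactants: 11
Product: 12 (2E,4S,5R)-6-({[tert-butyl(dimethyl)silyl]oxy}methyl)-5-[(4S)-2,2-dimethyl-1,3-dioxolan-4-yl]-2-iodohepta-2,6-dien-4-yl (2Z)-2-methylbut-2-enoate
Conditions: angelic acid, 2,4,6-trichlorobenzoyl chloride, Et3N, toluene, rt; then 11, 80 °C (no DMAP)
Reagents that add atoms: angelic acid [(2Z)-2-methylbut-2-enoic acid], C/C=C(/C)C(=O)O
Why: Yamaguchi esterification through the mixed anhydride acylates the hindered C8 carbinol with retention at C8, and leaving out DMAP avoids isomerisation of the angelate to the tiglate.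

Step 7
Reactants: 12
Product: 13 (2E,4S,5S)-5-[(1S)-1,2-dihydroxyethyl]-6-(hydroxymethyl)-2-iodohepta-2,6-dien-4-yl (2Z)-2-methylbut-2-enoate
Conditions: AcOH/THF/H2O (3:1:1), 45 °C
Reagents that add atoms: none
Why: Acid-catalysed hydrolysis removes the terminal acetonide and the primary allylic silyl ether together while the allylic angelate and the alkenyl iodide survive.

Step 8
Reactants: 13
Product: 16 (1S,2E)-1-[(2S,3R)-2-(hydroxymethyl)-4-methylidene-5-oxooxolan-3-yl]-3-iodobut-2-en-1-yl (2Z)-2-methylbut-2-enoate, via hydroxy enal 14 (not isolated), via lactol 15 (not isolated)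
Conditions: MnO2 (25 equiv), CH2Cl2, rt; then CSA (10 mol%)
Reagents that add atoms: none
Why: Oxidative lactonisation: MnO2 oxidises only the allylic C12 alcohol to enal 14, the C6 hydroxyl closes to lactol 15 which is oxidised on, and the acid finish funnels any six-membered isomer to the more stable trans-disubstituted γ-lactone, leaving C5-OH and all stereocentres untouched.

Step 9
Reactants: 17 (3S)-3-hydroxyoxolan-2-one [(S)-α-hydroxy-γ-butyrolactone]
Product: 18 (3S)-3-{[tert-butyl(dimethyl)silyl]oxy}oxolan-2-one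
Conditions: TBSCl, imidazole, DMF, rt
Reagents that add atoms: tert-butyldimethylsilyl chloride, CC(C)(C)[Si](C)(C)Cl
Why: Silylation protects the hydroxyl of the bought C3 stereocentre before organolithium addition.

Step 10
Reactants: 19 tributyl(iodomethyl)stannane; 20 (4-methoxyphenyl)methanol
Product: 21 tributyl{[(4-methoxyphenyl)methoxy]methyl}stannane
Conditions: NaH, THF/DMF, 0 °C → rt
Reagents that add atoms: none
Why: Williamson ether synthesis (SN2 of the alkoxide on the iodomethylstannane) gives the precursor of a protected hydroxymethyl anion (C15 and its oxygen).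

Step 11
Reactants: 18; 21
Product: 23 (3S)-3-{[tert-butyl(dimethyl)silyl]oxy}-5-hydroxy-1-[(4-methoxyphenyl)methoxy]pentan-2-one, via alkoxymethyllithium 22 (not isolated)
Conditions: 21, n-BuLi, THF, −78 °C; then 18, −78 °C; aq. NH4Cl
Reagents that add atoms: none
Why: Tin–lithium exchange gives alkoxymethyllithium 22, which adds once to the lactone carbonyl because the tetrahedral lithium alkoxide is stable at −78 °C, and C3 is not enolised at this temperature.

Step 12
Reactants: 23
Product: 24 (3S)-3-{[tert-butyl(dimethyl)silyl]oxy}-4-{[(4-methoxyphenyl)methoxy]methyl}pent-4-en-1-ol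
Conditions: Ph3PCH3Br, KOtBu (3 equiv each), THF, −78 → 0 °C
Reagents that add atoms: methyltriphenylphosphonium bromide, C[P+](c1ccccc1)(c1ccccc1)c1ccccc1.[Br-]
Why: Wittig methylenation of the ketone gives the 1,1-disubstituted olefin, addition of the unstabilised ylide at low temperature being faster than enolisation so that C3 keeps its configuration.

Step 13
Reactants: 24
Product: 25 (3S)-3-{[tert-butyl(dimethyl)silyl]oxy}-4-{[(4-methoxyphenyl)methoxy]methyl}pent-4-enal
Conditions: Dess–Martin periodinane, NaHCO3, CH2Cl2, 0 °C → rt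
Reagents that add atoms: none
Why: Dess–Martin oxidation of the primary alcohol under buffered non-basic conditions gives the β-silyloxy aldehyde without β-elimination.

Step 14
Reactants: 16; 25
Product: 26 coupled diol (C1–C10 bond formed; 1-OH as both epimers; 3-OTBS; 4-methylidene; 15-OPMB; CH2OH (C5) on the lactone; 8-O-angeloyl; 9E)
Conditions: CrCl2 (6 equiv), NiCl2 (2 mol%), DMSO, rt; 25 (1.5 equiv)
Reagents that add atoms: none
Why: Nozaki–Hiyama–Kishi coupling adds the (E)-alkenyl iodide to the aldehyde with retention of olefin geometry and tolerates the free hydroxyl, the esters and the lactone; the C1 epimer mixture is erased in step 15.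

Step 15
Reactants: 26
Product: 27 keto aldehyde (1-oxo enone; CHO (C5) on the lactone; 3-OTBS; 15-OPMB; 8-O-angeloyl; 9E)
Conditions: Dess–Martin periodinane (3 equiv), NaHCO3, CH2Cl2, rt
Reagents that add atoms: none
Why: One Dess–Martin oxidation converts the C1 allylic carbinol into the enone and the C5 primary alcohol into the aldehyde under non-basic conditions that spare C6 and the β-silyloxy ketone.

Step 16
Reactants: 27
Product: 28 trienone (1-oxo enone; vinyl (C5) on the lactone; 3-OTBS; 4-methylidene; 15-OPMB; 8-O-angeloyl; 9E)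
Conditions: CH2I2, Zn, Ti(OiPr)4, THF, rt
Reagents that add atoms: diiodomethane, ICI
Why: Takai methylenation with the gem-dizinc reagent is selective for the aldehyde over the conjugated ketone and the esters and is non-basic, so the α-oxygenated C6 centre is not epimerised.

Step 17
Reactants: 28
Product: 29 β-hydroxy enone ((3S)-3-OH; otherwise as 28)
Conditions: HF·pyridine, pyridine/THF, 0 °C → rt
Reagents that add atoms: none
Why: Fluoride cleavage of the secondary silyl ether frees the C3 hydroxyl under buffered conditions that do not cause retro-aldol or dehydration, and the PMB ether stays.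

Step 18
Reactants: 29
Product: 30 (1S,3S)-3-acetoxy-1-hydroxy diene (15-OPMB; vinyl on the lactone; 4-methylidene)
Conditions: CH3CHO (8 equiv), SmI2 (0.3 equiv, pre-mixed with the aldehyde), THF, −10 °C
Reagents that add atoms: acetaldehyde, CC=O
Why: Evans–Tishchenko reduction: the samarium-bound hemiacetal of the C3 hydroxyl and acetaldehyde delivers hydride intramolecularly through a six-membered chair transition state to the C1 ketone, giving the 1,3-anti (1S) alcohol and leaving the acetate on O3.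

Step 19
Reactants: 30
Product: 31 (1S,3S)-3-acetoxy-1,15-diol (ring-closing precursor)
Conditions: DDQ (1.5 equiv), CH2Cl2/pH 7 buffer (10:1), 0 °C
Reagents that add atoms: none
Why: Oxidative PMB cleavage by DDQ (benzylic hydride abstraction, then hydrolysis) frees the C15 hydroxyl without touching the esters or the allylic alcohol.

Step 20
Reactants: 31
Product: 32 target, (1S,3S,6R,7R,8R)-3-acetoxy-8-angeloyloxy-1,15-dihydroxygermacra-4Z,9E,11(13)-trien-12,6-olide
Conditions: second-generation Grubbs catalyst (20 mol%), 1,4-benzoquinone (20 mol%), toluene (0.5 mM), 80 °C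
Reagents that add atoms: none
Why: Ring-closing olefin metathesis: the carbene loads at the monosubstituted C5 vinyl group and closes onto the 1,1-disubstituted C4 olefin (helped by the free allylic C15 hydroxyl), forming the ten-membered ring with the cis (Z) C4=C5 bond that the medium ring prefers, with no stereocentre involved.

**Compound list**

1 | ethyl 2-(diethoxyphosphoryl)acrylate | CCOC(=O)C(=C)P(=O)(OCC)OCC | starting material
2 | but-2-yn-1-ol | CC#CCO | starting material
3 | (R)-2,2-dimethyl-1,3-dioxolane-4-carbaldehyde ((R)-glyceraldehyde acetonide) | O=C[C@H]1COC(C)(C)O1 | starting material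
4 | sodium salt of the carbanion of ethyl 3-(but-2-yn-1-yloxy)-2-(diethoxyphosphoryl)propanoate (not isolated) | CCOC(=O)[C-](COCC#CC)P(=O)(OCC)OCC.[Na+] | intermediate
5 | ethyl (2E)-2-[(but-2-yn-1-yloxy)methyl]-3-[(4S)-2,2-dimethyl-1,3-dioxolan-4-yl]prop-2-enoate | CCOC(=O)/C(COCC#CC)=C/[C@H]1COC(C)(C)O1 | intermediate
6 | (2Z)-2-[(but-2-yn-1-yloxy)methyl]-3-[(4S)-2,2-dimethyl-1,3-dioxolan-4-yl]prop-2-en-1-ol | OC/C(COCC#CC)=C/[C@H]1COC(C)(C)O1 | intermediate
7 | tert-butyl({(2E)-2-[(but-2-yn-1-yloxy)methyl]-3-[(4S)-2,2-dimethyl-1,3-dioxolan-4-yl]prop-2-en-1-yl}oxy)dimethylsilane | CC(C)(C)[Si](C)(C)OC/C(COCC#CC)=C/[C@H]1COC(C)(C)O1 | intermediate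
8 | lithiated propargylic ether of 7 (carbanion at C8; not isolated) | CC(C)(C)[Si](C)(C)OC/C(CO[CH-]C#CC)=C/[C@H]1COC(C)(C)O1.[Li+] | intermediate
9 | (3R,4S)-2-({[tert-butyl(dimethyl)silyl]oxy}methyl)-3-[(4S)-2,2-dimethyl-1,3-dioxolan-4-yl]hept-1-en-5-yn-4-ol | C=C(CO[Si](C)(C)C(C)(C)C)[C@H]([C@H](O)C#CC)[C@H]1COC(C)(C)O1 | intermediate
10 | C10-zirconated (E)-alkenylzirconocene chloride of 9, O8 also bound to Cp2ZrCl (not isolated) | C=C(CO[Si](C)(C)C(C)(C)C)[C@H]([C@H](O[Zr](Cl)(C1C=CC=C1)C1C=CC=C1)/C=C(\C)[Zr](Cl)(C1C=CC=C1)C1C=CC=C1)[C@H]1COC(C)(C)O1 | intermediate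
11 | (2E,4S,5R)-6-({[tert-butyl(dimethyl)silyl]oxy}methyl)-5-[(4S)-2,2-dimethyl-1,3-dioxolan-4-yl]-2-iodohepta-2,6-dien-4-ol | C=C(CO[Si](C)(C)C(C)(C)C)[C@H]([C@H](O)/C=C(\C)I)[C@H]1COC(C)(C)O1 | intermediate
12 | (2E,4S,5R)-6-({[tert-butyl(dimethyl)silyl]oxy}methyl)-5-[(4S)-2,2-dimethyl-1,3-dioxolan-4-yl]-2-iodohepta-2,6-dien-4-yl (2Z)-2-methylbut-2-enoate | C=C(CO[Si](C)(C)C(C)(C)C)[C@H]([C@H](OC(=O)/C(C)=C\C)/C=C(\C)I)[C@H]1COC(C)(C)O1 | intermediate
13 | (2E,4S,5S)-5-[(1S)-1,2-dihydroxyethyl]-6-(hydroxymethyl)-2-iodohepta-2,6-dien-4-yl (2Z)-2-methylbut-2-enoate | C=C(CO)[C@H]([C@H](OC(=O)/C(C)=C\C)/C=C(\C)I)[C@H](O)CO | intermediate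
14 | hydroxy enal: C12 aldehyde of 13 (not isolated) | C=C(C=O)[C@H]([C@H](OC(=O)/C(C)=C\C)/C=C(\C)I)[C@H](O)CO | intermediate
15 | lactol: cyclic hemiacetal of 14 through O6 (not isolated; anomers) | C=C1C(O)O[C@H](CO)[C@H]1[C@H](OC(=O)/C(C)=C\C)/C=C(\C)I | intermediate
16 | (1S,2E)-1-[(2S,3R)-2-(hydroxymethyl)-4-methylidene-5-oxooxolan-3-yl]-3-iodobut-2-en-1-yl (2Z)-2-methylbut-2-enoate | C=C1C(=O)O[C@H](CO)[C@H]1[C@H](OC(=O)/C(C)=C\C)/C=C(\C)I | intermediate
17 | (3S)-3-hydroxyoxolan-2-one ((S)-α-hydroxy-γ-butyrolactone) | O=C1OCC[C@@H]1O | starting material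
18 | (3S)-3-{[tert-butyl(dimethyl)silyl]oxy}oxolan-2-one | O=C1OCC[C@@H]1O[Si](C)(C)C(C)(C)C | intermediate
19 | tributyl(iodomethyl)stannane | CCCC[Sn](CCCC)(CCCC)CI | starting material
20 | (4-methoxyphenyl)methanol | COc1ccc(CO)cc1 | starting material
21 | tributyl{[(4-methoxyphenyl)methoxy]methyl}stannane | CCCC[Sn](CCCC)(CCCC)COCc1ccc(OC)cc1 | intermediate
22 | [(4-methoxyphenyl)methoxy]methyllithium (not isolated) | [Li+].[CH2-]OCc1ccc(OC)cc1 | intermediate
23 | (3S)-3-{[tert-butyl(dimethyl)silyl]oxy}-5-hydroxy-1-[(4-methoxyphenyl)methoxy]pentan-2-one | OCC[C@H](O[Si](C)(C)C(C)(C)C)C(=O)COCc1ccc(OC)cc1 | intermediate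
24 | (3S)-3-{[tert-butyl(dimethyl)silyl]oxy}-4-{[(4-methoxyphenyl)methoxy]methyl}pent-4-en-1-ol | OCC[C@H](O[Si](C)(C)C(C)(C)C)C(=C)COCc1ccc(OC)cc1 | intermediate
25 | (3S)-3-{[tert-butyl(dimethyl)silyl]oxy}-4-{[(4-methoxyphenyl)methoxy]methyl}pent-4-enal | O=CC[C@H](O[Si](C)(C)C(C)(C)C)C(=C)COCc1ccc(OC)cc1 | intermediate
26 | coupled diol: 16 joined through C10 to C1 of 25; 1-OH as both epimers; 3-OTBS; 15-OPMB | C=C1C(=O)O[C@H](CO)[C@H]1[C@H](OC(=O)/C(C)=C\C)/C=C(\C)C(O)C[C@H](O[Si](C)(C)C(C)(C)C)C(=C)COCc1ccc(OC)cc1 | intermediate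
27 | keto aldehyde: C1 enone and C5 aldehyde from 26 | C=C1C(=O)O[C@H](C=O)[C@H]1[C@H](OC(=O)/C(C)=C\C)/C=C(\C)C(=O)C[C@H](O[Si](C)(C)C(C)(C)C)C(=C)COCc1ccc(OC)cc1 | intermediate
28 | trienone: C5 vinyl on the lactone; 1-oxo; 3-OTBS; 15-OPMB | C=C1C(=O)O[C@H](C=C)[C@H]1[C@H](OC(=O)/C(C)=C\C)/C=C(\C)C(=O)C[C@H](O[Si](C)(C)C(C)(C)C)C(=C)COCc1ccc(OC)cc1 | intermediate
29 | β-hydroxy enone: (3S)-3-OH; 1-oxo; 15-OPMB | C=C1C(=O)O[C@H](C=C)[C@H]1[C@H](OC(=O)/C(C)=C\C)/C=C(\C)C(=O)C[C@H](O)C(=C)COCc1ccc(OC)cc1 | intermediate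
30 | (1S,3S)-3-acetoxy-1-hydroxy diene; 15-OPMB | C=C1C(=O)O[C@H](C=C)[C@H]1[C@H](OC(=O)/C(C)=C\C)/C=C(\C)[C@@H](O)C[C@H](OC(C)=O)C(=C)COCc1ccc(OC)cc1 | intermediate
31 | (1S,3S)-3-acetoxy-1,15-diol (acyclic ring-closing precursor) | C=C1C(=O)O[C@H](C=C)[C@H]1[C@H](OC(=O)/C(C)=C\C)/C=C(\C)[C@@H](O)C[C@H](OC(C)=O)C(=C)CO | intermediate
32 | (1S,3S,6R,7R,8R)-3-acetoxy-8-angeloyloxy-1,15-dihydroxygermacra-4Z,9E,11(13)-trien-12,6-olide | C=C1C(=O)O[C@@H]2/C=C(/CO)[C@@H](OC(C)=O)C[C@H](O)/C(C)=C/[C@@H](OC(=O)/C(C)=C\C)[C@@H]12 | target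

**Step count and risks**

Total: 20 steps. Longest linear sequence: 15 steps (steps 1–8, then 14–20); the west branch is steps 9–13.

Most likely to fail, 1: step 20 (metathesis to a ten-membered ring with a trisubstituted olefin from a hindered 1,1-disubstituted partner; dimers or the E isomer are possible). The fallback sets out from 29 and comes back at 32. It closes the ring before C1 is reduced: 29, with its free allylic C3 hydroxyl and sp2 C1, is treated with the second-generation Grubbs catalyst in dilute toluene at 80 °C to give the macrocyclic β-hydroxy enone F1. The Evans–Tishchenko reduction (CH3CHO, SmI2) is then run transannularly to give the 15-O-PMB ether of the target F2, and DDQ as in step 19 gives 32.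

Most likely to fail, 2: step 4 (the diastereocontrol rests on the substrate alone; the syn/anti ratio also suffers from any geometrical impurity in 7, and a [1,2]-shift can compete; a wrong facial sense at C7 would not be repaired by this fallback). The fallback sets out from 7 and comes back at 12. It sets C8 by SN2 inversion instead: the C8-epimeric (anti) alcohol F3, formed as the by-product or made on purpose from the geometrical isomer of 7, is hydrozirconated and iodinated as in step 5 to the alkenyl iodide F4. Mitsunobu esterification of F4 with angelic acid (PPh3, DIAD, toluene, 0 °C) inverts C8 and installs the ester in one operation, giving 12.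

Most likely to fail, 3: step 8 (the C5 and C6 hydroxyls compete for the enal, so a six-membered lactone or over-oxidation can result). The fallback sets out from 12 and comes back at 16. It fixes the oxidation state first and lets the lactone form under thermodynamic control: HF·pyridine removes only the silyl ether of 12 to give the allylic alcohol F5 (acetonide intact), MnO2 gives the enal F6, and NaClO2/NaH2PO4/2-methylbut-2-ene gives the acrylic acid F7. Aqueous trifluoroacetic acid then removes the acetonide and the freed C6 hydroxyl closes the more stable γ-lactone 16.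

**Further compounds**

F1 | step 20 | macrocyclic β-hydroxy enone (1-oxo, 3-hydroxy, 15-O-PMB analogue of 32) | C=C1C(=O)O[C@@H]2/C=C(/COCc3ccc(OC)cc3)[C@@H](O)CC(=O)/C(C)=C/[C@@H](OC(=O)/C(C)=C\C)[C@@H]12
F2 | step 20 | 15-O-(4-methoxybenzyl) ether of 32 | C=C1C(=O)O[C@@H]2/C=C(/COCc3ccc(OC)cc3)[C@@H](OC(C)=O)C[C@H](O)/C(C)=C/[C@@H](OC(=O)/C(C)=C\C)[C@@H]12
F3 | step 4 | (3R,4R)-2-({[tert-butyl(dimethyl)silyl]oxy}methyl)-3-[(4S)-2,2-dimethyl-1,3-dioxolan-4-yl]hept-1-en-5-yn-4-ol (C8 epimer of 9) | C=C(CO[Si](C)(C)C(C)(C)C)[C@H]([C@@H](O)C#CC)[C@H]1COC(C)(C)O1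
F4 | step 4 | (2E,4R,5R)-6-({[tert-butyl(dimethyl)silyl]oxy}methyl)-5-[(4S)-2,2-dimethyl-1,3-dioxolan-4-yl]-2-iodohepta-2,6-dien-4-ol (C8 epimer of 11) | C=C(CO[Si](C)(C)C(C)(C)C)[C@H]([C@@H](O)/C=C(\C)I)[C@H]1COC(C)(C)O1
F5 | step 8 | (2E,4S,5R)-5-[(4S)-2,2-dimethyl-1,3-dioxolan-4-yl]-6-(hydroxymethyl)-2-iodohepta-2,6-dien-4-yl (2Z)-2-methylbut-2-enoate | C=C(CO)[C@H]([C@H](OC(=O)/C(C)=C\C)/C=C(\C)I)[C@H]1COC(C)(C)O1
F6 | step 8 | C12 aldehyde (enal) of F5 | C=C(C=O)[C@H]([C@H](OC(=O)/C(C)=C\C)/C=C(\C)I)[C@H]1COC(C)(C)O1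
F7 | step 8 | C12 carboxylic acid (2-substituted acrylic acid) of F5 | C=C(C(=O)O)[C@H]([C@H](OC(=O)/C(C)=C\C)/C=C(\C)I)[C@H]1COC(C)(C)O1
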